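**Plan**

- Labels: C8 is the fully substituted oxirane carbon, C9 the oxirane CH2, C10 the CH2 that carries the isovalerate. The retrosynthesis cuts the formyl C=O (back to a vinyl group), then the two isovalerate O–acyl bonds, then the oxirane bonds C8–C9 and C8–O.
- Enabling feature: the phenol oxygen, the two arene carbons between it and C8, C8 itself and C10 can be closed to a five-membered aryl lactone (a benzofuran-2-one). In it C10 is the carbonyl carbon and C8 the acidic ring position 3.
- Forward order: the lactone ring is made first from an arylacetic acid, the vinyl group is attached by Stille coupling and C8 is chlorinated. The oxirane is then spiro-fused onto the lactone by a Darzens reaction with formaldehyde (C8–C9 first, then C8–O).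
- The lactone is finally opened by hydride at C10, both liberated oxygens are acylated in the same flask, and ozonolysis unmasks the aldehyde.
- Stereochemistry: C8 is the only stereocentre. It is set in the Darzens step by a chiral cinchona ammonium ion pair, and no later step breaks a bond at C8.

Key step: step 4

Assumption: which enolate face the cinchona ammonium cation shields cannot be fixed by analogy alone. The first run shows which of the pseudoenantiomeric cinchonine- and cinchonidine-derived salts leads to the (3R)-epoxide, and the route is written for that salt.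

**Route**

Step 1
Reactants: 1 2-(4-bromo-2-methoxyphenyl)acetic acid
Product: 3 6-bromo-1-benzofuran-2(3H)-one, via 2-(4-bromo-2-hydroxyphenyl)acetic acid 2 (not isolated)
Conditions: BBr3 (2.5 equiv), CH2Cl2, −78 °C → rt; H2O; then TsOH (cat.), toluene, reflux with azeotropic removal of water
Reagents that add atoms: none
Why: BBr3 cleaves the aryl methyl ether (Lewis acid O-demethylation) without touching the aryl bromide, and the freed ortho-hydroxyphenylacetic acid 2 closes to the five-membered aryl lactone on acid-catalysed dehydration (lactonisation).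

Step 2
Reactants: 3 6-bromo-1-benzofuran-2(3H)-one; 4 tributyl(ethenyl)stannane
Product: 5 6-ethenyl-1-benzofuran-2(3H)-one
Conditions: Pd(PPh3)4 (5 mol %), toluene, 100 °C, BHT (trace)
Reagents that add atoms: none
Why: Stille coupling (oxidative addition of the aryl bromide to zerovalent palladium, vinyl transfer from tin, reductive elimination) runs without base, so the acidic lactone CH2 and the aryl ester are left alone.

Step 3
Reactants: 5 6-ethenyl-1-benzofuran-2(3H)-one
Product: 7 rac-3-chloro-6-ethenyl-1-benzofuran-2(3H)-one, via 6-ethenyl-2-(trimethylsilyloxy)-1-benzofuran 6 (not isolated)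
Conditions: Me3SiCl (1.3 equiv), LiN(SiMe3)2 (1.05 equiv), THF, −78 → 0 °C; then NCS (1.0 equiv), −78 → 0 °C; pH 7 buffer, short silica plug
Reagents that add atoms: N-chlorosuccinimide, O=C1CCC(=O)N1Cl; chlorotrimethylsilane, C[Si](C)(C)Cl (its silyl group stays only in 6)
Why: Deprotonation at position 3 in the presence of Me3SiCl gives the aromatic silyl ketene acetal 6, which N-chlorosuccinimide chlorinates once at C3 (electrophilic α-chlorination of a silyl ketene acetal), since no base is left to enolise the more acidic monochloride and the styrene is inert to NCS at low temperature; the product is racemic and configurationally labile, which the next step tolerates.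

Step 4
Reactants: 7 rac-3-chloro-6-ethenyl-1-benzofuran-2(3H)-one; 8 formaldehyde
Product: 11 (3R)-6-ethenylspiro[1-benzofuran-3,2'-oxiran]-2-one, via chloro-enolate ion pair 9 (not isolated), via chlorohydrin alkoxide 10 (not isolated)
Conditions: O-allyl-N-(9-anthracenylmethyl)cinchoninium or -cinchonidinium bromide (10 mol %, the one pseudoenantiomer that gives (3R)-11), K2CO3 (powder, 2 equiv), CH2O (3 equiv, dry THF solution from cracked paraformaldehyde), toluene, 4 Å MS, −40 °C, slow addition of 7; cold filtration through neutral silica, used at once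
Reagents that add atoms: none
Why: Proposed new method: solid K2CO3 deprotonates the acidic C3–H of 7 at the interface and the planar, aromatic 3-chlorobenzofuran-2-olate passes into toluene as ion pair 9 with the appropriate cinchona ammonium cation, whose anthracenylmethyl and quinoline walls should leave one enolate face open to formaldehyde, so that C–C bond formation (aldol addition) gives the (3S)-chlorohydrin alkoxide 10. The alkoxide then displaces chloride at C3 from the rear with inversion in a 3-exo-tet closure, which forms the oxirane as a spiro ring on the lactone and turns the (3S)-aldolate into the (3R)-epoxide. The closest known reaction types are catalytic asymmetric Darzens reactions of 3-chlorooxindoles with aldehydes and the catalytic asymmetric hydroxymethylation of 3-substituted oxindoles with formaldehyde; neither has been shown for a 3-chlorobenzofuranone with formaldehyde. The one new stereocentre (C8) is controlled by the catalyst alone, because formaldehyde has no faces and both enantiomers of 7 converge on the same achiral enolate. The step needs enantiofacial selectivity, C- over O-attack and aldol addition faster than alkylation of the enolate by unreacted 7; the flat bicyclic enolate suits tight ion pairing, the chlorine blocks a second hydroxymethylation and makes the closure irreversible, and excess monomeric formaldehyde with slow addition of 7 keeps enolate and chloride apart.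

Step 5
Reactants: 11 (3R)-6-ethenylspiro[1-benzofuran-3,2'-oxiran]-2-one; 12 3-methylbutanoic anhydride
Product: 14 [(2R)-2-{4-ethenyl-2-[(3-methylbutanoyl)oxy]phenyl}oxiran-2-yl]methyl 3-methylbutanoate, via dialuminium diolate 13 (not isolated)
Conditions: i-Bu2AlH (3 equiv), CH2Cl2, −78 → −40 °C; then pyridine, DMAP, 12 (6 equiv), −78 → 0 °C; aq. potassium sodium tartrate
Reagents that add atoms: none
Why: i-Bu2AlH reduces the activated aryl lactone through the lactol aluminate, which opens to an aluminium phenoxide and an α-epoxy aldehyde that takes a second hydride, and the resulting dialuminium diolate 13 is acylated at both oxygens in the same flask by the anhydride under DMAP catalysis (ester reduction followed by in-situ acylation of aluminium alkoxides), so that no free phenoxide sits beside the oxirane and no bond at C8 is broken.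

Step 6
Reactants: 14 [(2R)-2-{4-ethenyl-2-[(3-methylbutanoyl)oxy]phenyl}oxiran-2-yl]methyl 3-methylbutanoate
Product: 15 [(2R)-2-{4-formyl-2-[(3-methylbutanoyl)oxy]phenyl}oxiran-2-yl]methyl 3-methylbutanoate
Conditions: O3, CH2Cl2, −78 °C; then Me2S, −78 °C → rt
Reagents that add atoms: ozone, O=[O+][O-]
Why: Ozonolysis with reductive work-up cleaves the only C=C bond to the aryl aldehyde and formaldehyde, while the oxirane, the two esters and the acyloxy-deactivated arene are inert to ozone at −78 °C.

**Compound list**

1 | 2-(4-bromo-2-methoxyphenyl)acetic acid | COc1cc(Br)ccc1CC(=O)O | starting material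
2 | 2-(4-bromo-2-hydroxyphenyl)acetic acid (formed in the flask in step 1) | Oc1cc(Br)ccc1CC(=O)O | intermediate
3 | 6-bromo-1-benzofuran-2(3H)-one | O=C1Cc2ccc(Br)cc2O1 | intermediate
4 | tributyl(ethenyl)stannane | C=C[Sn](CCCC)(CCCC)CCCC | starting material
5 | 6-ethenyl-1-benzofuran-2(3H)-one | O=C1Cc2ccc(C=C)cc2O1 | intermediate
6 | 6-ethenyl-2-(trimethylsilyloxy)-1-benzofuran (formed in the flask in step 3) | C[Si](C)(C)Oc1cc2ccc(C=C)cc2o1 | intermediate
7 | rac-3-chloro-6-ethenyl-1-benzofuran-2(3H)-one | C=Cc1ccc2C(Cl)C(=O)Oc2c1 | intermediate
8 | formaldehyde (monomer, generated from commercial paraformaldehyde) | C=O | starting material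
9 | 3-chloro-6-ethenyl-1-benzofuran-2-olate, ion pair with the O-allyl-N-(9-anthracenylmethyl)cinchoninium or -cinchonidinium cation (anion shown; formed in the flask in step 4) | [O-]c1oc2cc(C=C)ccc2c1Cl | intermediate
10 | (3S)-3-chloro-6-ethenyl-3-(oxidomethyl)-1-benzofuran-2(3H)-one, same cation (anion shown; formed in the flask in step 4) | O=C1Oc2cc(C=C)ccc2[C@]1(Cl)C[O-] | intermediate
11 | (3R)-6-ethenylspiro[1-benzofuran-3,2'-oxiran]-2-one | O=C1Oc2cc(C=C)ccc2[C@@]12CO2 | intermediate
12 | 3-methylbutanoic anhydride | CC(C)CC(=O)OC(=O)CC(C)C | starting material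
13 | bis(diisobutylaluminium) derivative of (2R)-2-(4-ethenyl-2-oxidophenyl)-2-(oxidomethyl)oxirane, Al on the phenol oxygen and on the C10 oxygen (formed in the flask in step 5) | CC(C)C[Al](CC(C)C)OC[C@@]1(c2ccc(C=C)cc2O[Al](CC(C)C)CC(C)C)CO1 | intermediate
14 | [(2R)-2-{4-ethenyl-2-[(3-methylbutanoyl)oxy]phenyl}oxiran-2-yl]methyl 3-methylbutanoate | CC(C)CC(=O)OC[C@@]1(c2ccc(C=C)cc2OC(=O)CC(C)C)CO1 | intermediate
15 | [(2R)-2-{4-formyl-2-[(3-methylbutanoyl)oxy]phenyl}oxiran-2-yl]methyl 3-methylbutanoate (CNP0274578.1) | CC(C)CC(=O)OC[C@@]1(c2ccc(C=O)cc2OC(=O)CC(C)C)CO1 | target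

**Step count**

Total steps: 6. Longest linear sequence: 6 steps (1 → 3 → 5 → 7 → 11 → 14 → 15).

**Steps most likely to fail**

Step 4 (proposed new method). Facial discrimination in the ion pair may be low. The chloro-enolate may also be alkylated by unreacted 7 faster than it adds to formaldehyde, and traces of water may open the strained aryl lactone. The fallback uses known chemistry only, sets out from 5 and returns at 14.
- Lactone 5 is opened by acid methanolysis (MeOH, H2SO4 cat., rt) to methyl 2-(4-ethenyl-2-hydroxyphenyl)acetate F1.
- The phenol is silylated (i-Pr3SiCl, imidazole, DMF) to methyl 2-{4-ethenyl-2-[tri(propan-2-yl)silyloxy]phenyl}acetate F2.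
- α-Methylenation with paraformaldehyde, K2CO3 and Bu4NHSO4 in toluene at 70 °C should give methyl 2-{4-ethenyl-2-[tri(propan-2-yl)silyloxy]phenyl}prop-2-enoate F3.
- i-Bu2AlH in CH2Cl2 at −78 °C reduces the ester to 2-{4-ethenyl-2-[tri(propan-2-yl)silyloxy]phenyl}prop-2-en-1-ol F4.
- Sharpless asymmetric epoxidation (Ti(Oi-Pr)4, L-(+)-diethyl tartrate, t-BuOOH, 4 Å MS, CH2Cl2, −20 °C) should, by the usual facial rule, deliver [(2S)-2-{4-ethenyl-2-[tri(propan-2-yl)silyloxy]phenyl}oxiran-2-yl]methanol F5. The styrenic vinyl group is not allylic to a hydroxyl and should stay intact.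
- Acylation with 12, Et3N and DMAP gives [(2R)-2-{4-ethenyl-2-[tri(propan-2-yl)silyloxy]phenyl}oxiran-2-yl]methyl 3-methylbutanoate F6. Bu4NF is then added to the same flask at −20 °C with excess 12 still present, so the phenoxide is acylated as it is set free, which gives 14.

Step 5. The reduction may stall at the lactol aluminate, so that acylation caps the lactol instead of the ring-opened diolate. On warming, aluminium may also assist opening of the benzylic oxirane. The fallback sets out from 11 and returns at 14. NaBH4 in THF/EtOH at −30 °C, a hydride without Lewis acidity that reduces aryl esters and glycidic esters but leaves oxiranes alone, should give after a cold pH 7 quench 5-ethenyl-2-[(2S)-2-(hydroxymethyl)oxiran-2-yl]phenol F7. This is not stored but acylated directly in a separate operation with 12, Et3N and DMAP in CH2Cl2 at −20 °C to reach 14.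

Step 3. Chlorination may run on to the 3,3-dichloride, or chlorine may add across the styrene. The fallback sets out from 5 and returns at 7. Diazo transfer with 4-acetamidobenzenesulfonyl azide and Et3N in MeCN at 0 °C gives 3-diazo-6-ethenyl-1-benzofuran-2(3H)-one F8. Dry HCl in Et2O at −20 °C then protonates the diazo carbon, and chloride takes the place of nitrogen, so exactly one chlorine is installed.

**Further compounds**

F1 | step 4 | methyl 2-(4-ethenyl-2-hydroxyphenyl)acetate | COC(=O)Cc1ccc(C=C)cc1O
F2 | step 4 | methyl 2-{4-ethenyl-2-[tri(propan-2-yl)silyloxy]phenyl}acetate | COC(=O)Cc1ccc(C=C)cc1O[Si](C(C)C)(C(C)C)C(C)C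
F3 | step 4 | methyl 2-{4-ethenyl-2-[tri(propan-2-yl)silyloxy]phenyl}prop-2-enoate | COC(=O)C(=C)c1ccc(C=C)cc1O[Si](C(C)C)(C(C)C)C(C)C
F4 | step 4 | 2-{4-ethenyl-2-[tri(propan-2-yl)silyloxy]phenyl}prop-2-en-1-ol | OCC(=C)c1ccc(C=C)cc1O[Si](C(C)C)(C(C)C)C(C)C
F5 | step 4 | [(2S)-2-{4-ethenyl-2-[tri(propan-2-yl)silyloxy]phenyl}oxiran-2-yl]methanol | OC[C@@]1(c2ccc(C=C)cc2O[Si](C(C)C)(C(C)C)C(C)C)CO1
F6 | step 4 | [(2R)-2-{4-ethenyl-2-[tri(propan-2-yl)silyloxy]phenyl}oxiran-2-yl]methyl 3-methylbutanoate | CC(C)CC(=O)OC[C@@]1(c2ccc(C=C)cc2O[Si](C(C)C)(C(C)C)C(C)C)CO1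
F7 | step 5 | 5-ethenyl-2-[(2S)-2-(hydroxymethyl)oxiran-2-yl]phenol | OC[C@@]1(c2ccc(C=C)cc2O)CO1
F8 | step 3 | 3-diazo-6-ethenyl-1-benzofuran-2(3H)-one | [N-]=[N+]=C1C(=O)Oc2cc(C=C)ccc12
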